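## Retrosynthetic overview

- The 13 benzyl ethers and two aryl bromides fall in a final hydrogenolysis; the protected trimer is cut at the two interflavan bonds as C4-cation/arene Friedel–Crafts unions, C4(middle)–C6(bottom) last and C4(top)–C8(middle) before it. The middle and bottom units come from (−)-epicatechin and (+)-catechin with their rings intact.
- Only the top unit is built de novo: its pyran ring (ring C) is cut at O1–C8a and at C4a–C4. This gives 3,5-bis(benzyloxy)benzyne (ring A) and an acyclic syn-2,3-dioxygenated 3-arylpropanoic morpholine amide (O1–C2–C3–C4, ring B on C2) from an Evans syn glycolate aldol.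
- Enabling feature: in ring A of the top unit, C8a (carries O1) and C4a (carries C4) are adjacent and C4a is flanked by the C5 oxygen. A 3-alkoxy aryne delivers exactly this pattern: the nucleophile goes to the distal carbon and the carbanion forms next to the alkoxy group. C4 sits 1,4 to O1 and can be a carbonyl carbon.
- Ring order: rings A and B enter as preformed benzenes, ring C of the top unit closes in the key step, and the chroman rings of the other two units are never opened.

Key step: step 7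

Remark: the C4 carbinol carbon created in step 8 is carried through step 9 as an epimer mixture (left open in the SMILES), because both epimers ionize to the same C4 cation in step 11.

## Route

Step 1
Reactants: 1 3,5-bis(benzyloxy)phenol
Product: 2 3,5-bis(benzyloxy)phenyl N-isopropylcarbamate
Conditions: i-PrNCO (1.5 equiv), Et3N (cat.), CH2Cl2, rt
Reagents that add atoms: isopropyl isocyanate CC(C)N=C=O
Why: Base-catalysed addition of the phenol to the isocyanate installs a cleavable directing group for ortho-metalation; no stereocenter is involved.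

Step 2
Reactants: 2 3,5-bis(benzyloxy)phenyl N-isopropylcarbamate
Product: 4 3,5-bis(benzyloxy)-2-(trimethylsilyl)phenyl N-isopropylcarbamate, via N-silyl carbamate 3 (not isolated)
Conditions: TBSOTf (1.1 equiv), TMEDA (1.1 equiv), Et2O, 0 °C → rt; then TMEDA (2 equiv), n-BuLi (2.2 equiv), −78 °C; then TMSCl (3 equiv), −78 °C → rt; aq. HCl work-up
Reagents that add atoms: chlorotrimethylsilane C[Si](C)(C)Cl; tert-butyldimethylsilyl trifluoromethanesulfonate CC(C)(C)[Si](C)(C)OS(=O)(=O)C(F)(F)F (its silyl group stays only in intermediate 3)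
Why: Directed ortho-metalation: N-silylation masks the N–H, n-BuLi/TMEDA then lithiates the ring carbon flanked by the carbamate and a benzyloxy group (the doubly activated site), TMSCl traps it and the aqueous acid removes the N-silyl group.

Step 3
Reactants: 4 3,5-bis(benzyloxy)-2-(trimethylsilyl)phenyl N-isopropylcarbamate
Product: 6 3,5-bis(benzyloxy)-2-(trimethylsilyl)phenyl trifluoromethanesulfonate, via silylphenol 5 (not isolated)
Conditions: DBU (1.5 equiv), Et2NH (1.2 equiv), MeCN, 40 °C; then PhNTf2 (1.5 equiv), rt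
Reagents that add atoms: N-phenylbis(trifluoromethanesulfonimide) FC(F)(F)S(=O)(=O)N(c1ccccc1)S(=O)(=O)C(F)(F)F
Why: DBU induces E1cB loss of isopropyl isocyanate (trapped by Et2NH as a urea) and the freed phenoxide is triflated in the same flask, the standard entry to 2-silylaryl triflate aryne precursors.

Step 4
Reactants: 7 (S)-4-benzyloxazolidin-2-one, 8 (benzyloxy)acetyl chloride
Product: 9 (S)-4-benzyl-3-[(benzyloxy)acetyl]oxazolidin-2-one
Conditions: n-BuLi (1.0 equiv), THF, −78 °C; then 8, −78 °C → 0 °C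
Reagents that add atoms: none
Why: N-acylation of the lithiated oxazolidinone auxiliary by the acid chloride is a routine imide synthesis; the auxiliary stereocenter is untouched.

Step 5
Reactants: 9 (S)-4-benzyl-3-[(benzyloxy)acetyl]oxazolidin-2-one, 10 3,4-bis(benzyloxy)benzaldehyde
Product: 12 (S)-4-benzyl-3-[(2S,3R)-2-(benzyloxy)-3-[3,4-bis(benzyloxy)phenyl]-3-hydroxypropanoyl]oxazolidin-2-one, via boron enolate 11 (not isolated)
Conditions: Bu2BOTf (1.1 equiv), Et3N (1.3 equiv), CH2Cl2, −78 °C → 0 °C; then 10, −78 °C → 0 °C; pH 7 buffer, MeOH, 30% H2O2, 0 °C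
Reagents that add atoms: dibutylboron trifluoromethanesulfonate CCCCB(CCCC)OS(=O)(=O)C(F)(F)F (boron stays only in intermediate 11)
Why: Evans syn glycolate aldol: the (Z)-boron enolate reacts through a closed chair transition state on the face left open by the benzyl group of the (S)-auxiliary, which should give the (2S,3R) syn adduct and thereby sets the future C3 and C2 of the top unit.

Step 6
Reactants: 12 (S)-4-benzyl-3-[(2S,3R)-2-(benzyloxy)-3-[3,4-bis(benzyloxy)phenyl]-3-hydroxypropanoyl]oxazolidin-2-one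
Product: 13 (2S,3R)-2-(benzyloxy)-3-[3,4-bis(benzyloxy)phenyl]-3-hydroxy-1-(morpholin-4-yl)propan-1-one
Conditions: morpholine (3 equiv), AlMe3 (3 equiv), CH2Cl2, 0 °C → rt; aq. potassium sodium tartrate
Reagents that add atoms: morpholine C1COCCN1
Why: Aminolysis with the dimethylaluminium amide of morpholine (Weinreb aminolysis) cleaves the exocyclic imide carbonyl, helped by the β-aluminium alkoxide, and leaves both stereocenters and the free benzylic hydroxyl intact.

Step 7
Reactants: 13 (2S,3R)-2-(benzyloxy)-3-[3,4-bis(benzyloxy)phenyl]-3-hydroxy-1-(morpholin-4-yl)propan-1-one, 6 3,5-bis(benzyloxy)-2-(trimethylsilyl)phenyl trifluoromethanesulfonate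
Product: 17 (2R,3S)-3,5,7-tris(benzyloxy)-2-[3,4-bis(benzyloxy)phenyl]chroman-4-one (2,3-cis), via sodium alkoxide 14 (not isolated), via aryne 15 (not isolated), via hemiaminal alkoxide 16 (not isolated)
Conditions: NaH (1.05 equiv), THF, 0 °C; then 6 (1.3 equiv), CsF (3 equiv), 18-crown-6 (cat.), THF, 0 °C → rt; then AcOH, H2O, 0 °C
Reagents that add atoms: sodium hydride [Na+].[H-] (sodium stays only in intermediates 14 and 16)
Why: Proposed new method: NaH converts 13 into alkoxide 14 while fluoride removes the silyl group of 6 and triflate leaves to give aryne 15; the alkoxide oxygen adds to the aryne carbon remote from the flanking benzyloxy group (the future C8a), and the aryl anion formed on the carbon next to that benzyloxy group (the future C4a) attacks the tethered amide carbonyl (the future C4) to give hemiaminal alkoxide 16, which releases ketone 17 only on the acidic quench. The closest known reaction type is the fluoride-mediated annulation of arynes with salicylates and salicylaldehydes to xanthones and xanthenols (phenoxide addition, then intramolecular capture of the aryl anion by the carbonyl group), together with aryne insertions into amide C–N bonds; new here are an aliphatic secondary alkoxide as the nucleophile and a tertiary amide as the internal acceptor. Ring C closes by a 6-exo-trig addition of the aryl anion to the C=O group, after O1–C8a has formed intermolecularly. No stereocenter of the product is created in this step: C2 and C3 come unchanged from the aldol (the C2–O bond is never broken, and C3–H stays next to an amide, not a ketone, until the quench), and the hemiaminal carbon becomes the carbonyl carbon. The step needs regioselective aryne addition, secured by the inductive and distortion effect of the benzyloxy group adjacent to the aryne bond, and ring closure faster than protonation of the aryl anion, secured by a preformed alkoxide in aprotic THF without any O–H donor. Retro-aldol cleavage of 14 and collapse of 16 to a base-sensitive ketone in the flask are both disfavoured because an amide enolate and a morpholide anion are poor leaving groups.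

Step 8
Reactants: 17 (2R,3S)-3,5,7-tris(benzyloxy)-2-[3,4-bis(benzyloxy)phenyl]chroman-4-one
Product: 18 (2R,3R)-3,5,7-tris(benzyloxy)-2-[3,4-bis(benzyloxy)phenyl]chroman-4-ol (C4 epimer mixture)
Conditions: NaBH4, CeCl3·7H2O, THF/MeOH (1:1), −20 °C → 0 °C
Reagents that add atoms: none
Why: Luche reduction of the aryl ketone under nearly neutral conditions should outrun epimerization at the α-carbon; the configuration of the new carbinol is irrelevant because it is ionized in step 11.

Step 9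
Reactants: 18 (2R,3R)-3,5,7-tris(benzyloxy)-2-[3,4-bis(benzyloxy)phenyl]chroman-4-ol
Product: 19 (2R,3R)-3,5,7-tris(benzyloxy)-2-[3,4-bis(benzyloxy)phenyl]-8-bromochroman-4-ol (C4 epimer mixture)
Conditions: NBS (1.0 equiv), CH2Cl2, −40 °C → −20 °C, dark
Reagents that add atoms: N-bromosuccinimide O=C1CCC(=O)N1Br
Why: Electrophilic aromatic bromination of benzylated flavan-3-ols goes selectively to C8 of ring A, which places a bromine cap on the most nucleophilic position of the top unit and blocks self-condensation in the later cation chemistry.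

Step 10
Reactants: 20 (−)-epicatechin
Product: 21 5,7,3',4'-tetra-O-benzyl-(−)-epicatechin
Conditions: BnBr (4.4 equiv), K2CO3 (4.5 equiv), DMF, 0 °C → rt
Reagents that add atoms: benzyl bromide BrCc1ccccc1
Why: Williamson O-benzylation of the four phenols; K2CO3 does not deprotonate the aliphatic 3-OH, and the low temperature limits C2 epimerization.

Step 11
Reactants: 19 (2R,3R)-3,5,7-tris(benzyloxy)-2-[3,4-bis(benzyloxy)phenyl]-8-bromochroman-4-ol, 21 5,7,3',4'-tetra-O-benzyl-(−)-epicatechin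
Product: 22 3,5,7,3',4'-penta-O-benzyl-8-bromoepicatechin-(4β→8)-5,7,3',4'-tetra-O-benzylepicatechin
Conditions: 21 (3 equiv), BF3·OEt2 (0.5 equiv), 4 Å molecular sieves, CH2Cl2, −78 °C → −30 °C
Reagents that add atoms: none
Why: Lewis-acid ionization of the C4 carbinol gives the benzylic cation stabilized by ring A, and Friedel–Crafts attack by C8 of 21 on the β face, anti to the 2-aryl and 3-benzyloxy groups, sets the 4β configuration; the excess nucleophile and the bromine cap suppress oligomers.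

Step 12
Reactants: 22 3,5,7,3',4'-penta-O-benzyl-8-bromoepicatechin-(4β→8)-5,7,3',4'-tetra-O-benzylepicatechin
Product: 23 3,5,7,3',4'-penta-O-benzyl-8-bromoepicatechin-(4β→8)-5,7,3',4'-tetra-O-benzyl-4β-(2-ethoxyethoxy)epicatechin
Conditions: DDQ (2 equiv), 2-ethoxyethanol (5 equiv), CH2Cl2, rt
Reagents that add atoms: 2-ethoxyethanol CCOCCO
Why: DDQ benzylic oxidation: hydride is abstracted from the only CH2-type C4 (lower unit; the C4–H of the upper unit is tertiary and shielded by two ortho-disubstituted rings) and the alcohol traps the cation on the β face, trans to the 3-OH and 2-aryl groups.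

Step 13
Reactants: 24 (+)-catechin
Product: 25 5,7,3',4'-tetra-O-benzyl-(+)-catechin
Conditions: BnBr (4.4 equiv), K2CO3 (4.5 equiv), DMF, 0 °C → rt
Reagents that add atoms: benzyl bromide BrCc1ccccc1
Why: Williamson O-benzylation of the four phenols, as in step 10; the stereocenters are untouched.

Step 14
Reactants: 25 5,7,3',4'-tetra-O-benzyl-(+)-catechin
Product: 26 8-bromo-5,7,3',4'-tetra-O-benzyl-(+)-catechin
Conditions: NBS (1.0 equiv), CH2Cl2, −78 °C → rt
Reagents that add atoms: N-bromosuccinimide O=C1CCC(=O)N1Br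
Why: Regioselective electrophilic bromination at C8 leaves C6 as the only free position of ring A, which will direct the next interflavan bond to C6.

Step 15
Reactants: 23 3,5,7,3',4'-penta-O-benzyl-8-bromoepicatechin-(4β→8)-5,7,3',4'-tetra-O-benzyl-4β-(2-ethoxyethoxy)epicatechin, 26 8-bromo-5,7,3',4'-tetra-O-benzyl-(+)-catechin
Product: 27 3,5,7,3',4'-penta-O-benzyl-8-bromoepicatechin-(4β→8)-5,7,3',4'-tetra-O-benzylepicatechin-(4β→6)-8-bromo-5,7,3',4'-tetra-O-benzylcatechin
Conditions: 26 (4 equiv), TMSOTf (0.5 equiv), CH2Cl2, −78 °C → −20 °C; then Et3N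
Reagents that add atoms: none
Why: TMSOTf ionizes the C4 ether of the middle unit and the halo-capped nucleophile can react only at C6 (Friedel–Crafts, halo-capping strategy for 4→6 bonds); attack on the β face, anti to the 2-aryl and 3-OH groups of the middle unit, sets the second 4β center.

Step 16
Reactants: 27 3,5,7,3',4'-penta-O-benzyl-8-bromoepicatechin-(4β→8)-5,7,3',4'-tetra-O-benzylepicatechin-(4β→6)-8-bromo-5,7,3',4'-tetra-O-benzylcatechin
Product: 28 arecatannin B1, epicatechin-(4β→8)-epicatechin-(4β→6)-catechin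
Conditions: H2 (1 atm), Pd(OH)2/C, Et3N (2.2 equiv), THF/MeOH/H2O (20:20:1), rt
Reagents that add atoms: none
Why: Catalytic hydrogenolysis cleaves both aryl C–Br bonds (Et3N takes up the HBr, protecting the acid-labile interflavan bonds) and all thirteen benzyl ethers without touching any stereocenter.

## Compound list

1 | 3,5-bis(benzyloxy)phenol | Oc1cc(OCc2ccccc2)cc(OCc2ccccc2)c1 | starting material
2 | 3,5-bis(benzyloxy)phenyl N-isopropylcarbamate | CC(C)NC(=O)Oc1cc(OCc2ccccc2)cc(OCc2ccccc2)c1 | intermediate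
3 | 3,5-bis(benzyloxy)phenyl N-(tert-butyldimethylsilyl)-N-isopropylcarbamate | CC(C)N(C(=O)Oc1cc(OCc2ccccc2)cc(OCc2ccccc2)c1)[Si](C)(C)C(C)(C)C | intermediate
4 | 3,5-bis(benzyloxy)-2-(trimethylsilyl)phenyl N-isopropylcarbamate | CC(C)NC(=O)Oc1cc(OCc2ccccc2)cc(OCc2ccccc2)c1[Si](C)(C)C | intermediate
5 | 3,5-bis(benzyloxy)-2-(trimethylsilyl)phenol | Oc1cc(OCc2ccccc2)cc(OCc2ccccc2)c1[Si](C)(C)C | intermediate
6 | 3,5-bis(benzyloxy)-2-(trimethylsilyl)phenyl trifluoromethanesulfonate | FC(F)(F)S(=O)(=O)Oc1cc(OCc2ccccc2)cc(OCc2ccccc2)c1[Si](C)(C)C | intermediate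
7 | (S)-4-benzyloxazolidin-2-one | O=C1N[C@@H](Cc2ccccc2)CO1 | starting material
8 | (benzyloxy)acetyl chloride | O=C(Cl)COCc1ccccc1 | starting material
9 | (S)-4-benzyl-3-[(benzyloxy)acetyl]oxazolidin-2-one | O=C(COCc1ccccc1)N1C(=O)OC[C@@H]1Cc1ccccc1 | intermediate
10 | 3,4-bis(benzyloxy)benzaldehyde | O=Cc1ccc(OCc2ccccc2)c(OCc2ccccc2)c1 | starting material
11 | (Z)-dibutylboron enolate of 9 | CCCCB(CCCC)O/C(=C\OCc1ccccc1)N1C(=O)OC[C@@H]1Cc1ccccc1 | intermediate
12 | (S)-4-benzyl-3-[(2S,3R)-2-(benzyloxy)-3-[3,4-bis(benzyloxy)phenyl]-3-hydroxypropanoyl]oxazolidin-2-one | O[C@H](c1ccc(OCc2ccccc2)c(OCc2ccccc2)c1)[C@H](OCc1ccccc1)C(=O)N1C(=O)OC[C@@H]1Cc1ccccc1 | intermediate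
13 | (2S,3R)-2-(benzyloxy)-3-[3,4-bis(benzyloxy)phenyl]-3-hydroxy-1-(morpholin-4-yl)propan-1-one | O[C@H](c1ccc(OCc2ccccc2)c(OCc2ccccc2)c1)[C@H](OCc1ccccc1)C(=O)N1CCOCC1 | intermediate
14 | sodium alkoxide of 13 | [Na+].[O-][C@H](c1ccc(OCc2ccccc2)c(OCc2ccccc2)c1)[C@H](OCc1ccccc1)C(=O)N1CCOCC1 | intermediate
15 | 3,5-bis(benzyloxy)benzyne | C(c1ccccc1)OC1=CC(OCc2ccccc2)=CC#C1 | intermediate
16 | sodium (2R,3S)-3,5,7-tris(benzyloxy)-2-[3,4-bis(benzyloxy)phenyl]-4-(morpholin-4-yl)chroman-4-olate (hemiaminal carbon left open) | c1ccccc1COc1cc(OCc2ccccc2)c2c(c1)O[C@H](c1ccc(OCc3ccccc3)c(OCc3ccccc3)c1)[C@H](OCc1ccccc1)C2([O-])N1CCOCC1.[Na+] | intermediate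
17 | (2R,3S)-3,5,7-tris(benzyloxy)-2-[3,4-bis(benzyloxy)phenyl]chroman-4-one | c1ccccc1COc1cc(OCc2ccccc2)c2c(c1)O[C@H](c1ccc(OCc3ccccc3)c(OCc3ccccc3)c1)[C@H](OCc1ccccc1)C2=O | intermediate
18 | (2R,3R)-3,5,7-tris(benzyloxy)-2-[3,4-bis(benzyloxy)phenyl]chroman-4-ol (C4 epimer mixture) | c1ccccc1COc1cc(OCc2ccccc2)c2c(c1)O[C@H](c1ccc(OCc3ccccc3)c(OCc3ccccc3)c1)[C@H](OCc1ccccc1)C2O | intermediate
19 | (2R,3R)-3,5,7-tris(benzyloxy)-2-[3,4-bis(benzyloxy)phenyl]-8-bromochroman-4-ol (C4 epimer mixture) | c1ccccc1COc1cc(OCc2ccccc2)c2c(c1Br)O[C@H](c1ccc(OCc3ccccc3)c(OCc3ccccc3)c1)[C@H](OCc1ccccc1)C2O | intermediate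
20 | (−)-epicatechin | Oc1cc(O)c2c(c1)O[C@H](c1ccc(O)c(O)c1)[C@H](O)C2 | starting material
21 | 5,7,3',4'-tetra-O-benzyl-(−)-epicatechin | c1ccccc1COc1cc(OCc2ccccc2)c2c(c1)O[C@H](c1ccc(OCc3ccccc3)c(OCc3ccccc3)c1)[C@H](O)C2 | intermediate
22 | 3,5,7,3',4'-penta-O-benzyl-8-bromoepicatechin-(4β→8)-5,7,3',4'-tetra-O-benzylepicatechin | c1ccccc1COc1cc(OCc2ccccc2)c2c(c1Br)O[C@H](c1ccc(OCc3ccccc3)c(OCc3ccccc3)c1)[C@H](OCc1ccccc1)[C@H]2c1c(OCc2ccccc2)cc(OCc2ccccc2)c2c1O[C@H](c1ccc(OCc3ccccc3)c(OCc3ccccc3)c1)[C@H](O)C2 | intermediate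
23 | 3,5,7,3',4'-penta-O-benzyl-8-bromoepicatechin-(4β→8)-5,7,3',4'-tetra-O-benzyl-4β-(2-ethoxyethoxy)epicatechin | c1ccccc1COc1cc(OCc2ccccc2)c2c(c1Br)O[C@H](c1ccc(OCc3ccccc3)c(OCc3ccccc3)c1)[C@H](OCc1ccccc1)[C@H]2c1c(OCc2ccccc2)cc(OCc2ccccc2)c2c1O[C@H](c1ccc(OCc3ccccc3)c(OCc3ccccc3)c1)[C@H](O)[C@H]2OCCOCC | intermediate
24 | (+)-catechin | Oc1cc(O)c2c(c1)O[C@H](c1ccc(O)c(O)c1)[C@@H](O)C2 | starting material
25 | 5,7,3',4'-tetra-O-benzyl-(+)-catechin | c1ccccc1COc1cc(OCc2ccccc2)c2c(c1)O[C@H](c1ccc(OCc3ccccc3)c(OCc3ccccc3)c1)[C@@H](O)C2 | intermediate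
26 | 8-bromo-5,7,3',4'-tetra-O-benzyl-(+)-catechin | c1ccccc1COc1cc(OCc2ccccc2)c2c(c1Br)O[C@H](c1ccc(OCc3ccccc3)c(OCc3ccccc3)c1)[C@@H](O)C2 | intermediate
27 | 3,5,7,3',4'-penta-O-benzyl-8-bromoepicatechin-(4β→8)-5,7,3',4'-tetra-O-benzylepicatechin-(4β→6)-8-bromo-5,7,3',4'-tetra-O-benzylcatechin | c1ccccc1COc1cc(OCc2ccccc2)c2c(c1Br)O[C@H](c1ccc(OCc3ccccc3)c(OCc3ccccc3)c1)[C@H](OCc1ccccc1)[C@H]2c1c(OCc2ccccc2)cc(OCc2ccccc2)c2c1O[C@H](c1ccc(OCc3ccccc3)c(OCc3ccccc3)c1)[C@H](O)[C@H]2c1c(OCc2ccccc2)c(Br)c2c(c1OCc1ccccc1)C[C@H](O)[C@@H](c1ccc(OCc3ccccc3)c(OCc3ccccc3)c1)O2 | intermediate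
28 | arecatannin B1 | Oc1cc(O)c2c(c1)O[C@H](c1ccc(O)c(O)c1)[C@H](O)[C@H]2c1c(O)cc(O)c2c1O[C@H](c1ccc(O)c(O)c1)[C@H](O)[C@H]2c1c(O)cc2c(c1O)C[C@H](O)[C@@H](c1ccc(O)c(O)c1)O2 | target

## Step count and risks

Total: 16 steps. Longest linear sequence: 10 steps (steps 4, 5, 6, 7, 8, 9, 11, 12, 15, 16; the aryne branch through steps 1, 2, 3 and 7 is equally long).

Steps most likely to fail:

1. Step 7 (proposed new method). The aryl anion may be protonated before it closes the ring, or the alkoxide may attack the sulfur of the triflate instead of adding to the aryne, so that only an open aryl ether or recovered amide is obtained. Fallback with known chemistry, setting out from compound 21 and returning at compound 18: the 3-hydroxyl of 21 is benzylated (NaH, BnBr, DMF, 0 °C) to give 3,5,7,3',4'-penta-O-benzyl-(−)-epicatechin F1. DDQ oxidation of F1 in CH2Cl2/H2O should then functionalize C4, with water trapping the cation on the β face, to give 18 as its 4β epimer, which enters step 9 unchanged. This takes the top unit from the chiral pool instead of building ring C.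

2. Step 12. Hydride abstraction may take place at the doubly benzylic C4–H of the upper unit and lead to cleavage or over-oxidation of the first interflavan bond. Fallback with orthogonal activation, setting out from compound 21 and returning at compound 27: 21 is oxidized at the monomer stage (DDQ, 2-ethoxyethanol, CH2Cl2) to 5,7,3',4'-tetra-O-benzyl-4β-(2-ethoxyethoxy)epicatechin F2. Exchange with thiophenol (PhSH, BF3·OEt2, CH2Cl2, −78 °C) gives 5,7,3',4'-tetra-O-benzyl-4β-(phenylsulfanyl)epicatechin F3. The thioether is inert to the oxophilic Lewis acid, so F3 (3 equiv) is coupled with 19 (BF3·OEt2, CH2Cl2, −78 °C) to the dimer 3,5,7,3',4'-penta-O-benzyl-8-bromoepicatechin-(4β→8)-5,7,3',4'-tetra-O-benzyl-4β-(phenylsulfanyl)epicatechin F4. Thiophilic activation of F4 (AgBF4, THF, 0 °C) in the presence of 26 then gives 27.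

3. Step 15. Attack of the hindered, bromine-deactivated C6 of 26 on the bulky dimeric cation may be too slow, so that self-condensation through a free C6 of the electrophile or decomposition of the cation wins. Fallback that reverses the order of fragment union, setting out from compound 21 and returning at compound 27: 21 is iodinated (N-iodosuccinimide, CH2Cl2, −40 °C) to 8-iodo-5,7,3',4'-tetra-O-benzylepicatechin F5 and oxidized (DDQ, 2-ethoxyethanol) to 8-iodo-5,7,3',4'-tetra-O-benzyl-4β-(2-ethoxyethoxy)epicatechin F6. The small, halo-capped monomer cation from F6 is coupled with 26 (TMSOTf, CH2Cl2, −78 °C) to 8-iodo-5,7,3',4'-tetra-O-benzylepicatechin-(4β→6)-8-bromo-5,7,3',4'-tetra-O-benzylcatechin F7. Selective iodine–magnesium exchange (i-PrMgCl·LiCl, THF, −40 °C; then MeOH) removes only the iodine and gives 5,7,3',4'-tetra-O-benzylepicatechin-(4β→6)-8-bromo-5,7,3',4'-tetra-O-benzylcatechin F8. Its free C8 is then joined to the cation from 19 (BF3·OEt2, CH2Cl2, −78 °C) to give 27.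

## Further compounds

F1 | step 7 | 3,5,7,3',4'-penta-O-benzyl-(−)-epicatechin | c1ccccc1COc1cc(OCc2ccccc2)c2c(c1)O[C@H](c1ccc(OCc3ccccc3)c(OCc3ccccc3)c1)[C@H](OCc1ccccc1)C2
F2 | step 12 | 5,7,3',4'-tetra-O-benzyl-4β-(2-ethoxyethoxy)epicatechin | c1ccccc1COc1cc(OCc2ccccc2)c2c(c1)O[C@H](c1ccc(OCc3ccccc3)c(OCc3ccccc3)c1)[C@H](O)[C@H]2OCCOCC
F3 | step 12 | 5,7,3',4'-tetra-O-benzyl-4β-(phenylsulfanyl)epicatechin | c1ccccc1COc1cc(OCc2ccccc2)c2c(c1)O[C@H](c1ccc(OCc3ccccc3)c(OCc3ccccc3)c1)[C@H](O)[C@H]2Sc1ccccc1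
F4 | step 12 | 3,5,7,3',4'-penta-O-benzyl-8-bromoepicatechin-(4β→8)-5,7,3',4'-tetra-O-benzyl-4β-(phenylsulfanyl)epicatechin | c1ccccc1COc1cc(OCc2ccccc2)c2c(c1Br)O[C@H](c1ccc(OCc3ccccc3)c(OCc3ccccc3)c1)[C@H](OCc1ccccc1)[C@H]2c1c(OCc2ccccc2)cc(OCc2ccccc2)c2c1O[C@H](c1ccc(OCc3ccccc3)c(OCc3ccccc3)c1)[C@H](O)[C@H]2Sc1ccccc1
F5 | step 15 | 8-iodo-5,7,3',4'-tetra-O-benzylepicatechin | c1ccccc1COc1cc(OCc2ccccc2)c2c(c1I)O[C@H](c1ccc(OCc3ccccc3)c(OCc3ccccc3)c1)[C@H](O)C2
F6 | step 15 | 8-iodo-5,7,3',4'-tetra-O-benzyl-4β-(2-ethoxyethoxy)epicatechin | c1ccccc1COc1cc(OCc2ccccc2)c2c(c1I)O[C@H](c1ccc(OCc3ccccc3)c(OCc3ccccc3)c1)[C@H](O)[C@H]2OCCOCC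
F7 | step 15 | 8-iodo-5,7,3',4'-tetra-O-benzylepicatechin-(4β→6)-8-bromo-5,7,3',4'-tetra-O-benzylcatechin | c1ccccc1COc1cc(OCc2ccccc2)c2c(c1I)O[C@H](c1ccc(OCc3ccccc3)c(OCc3ccccc3)c1)[C@H](O)[C@H]2c1c(OCc2ccccc2)c(Br)c2c(c1OCc1ccccc1)C[C@H](O)[C@@H](c1ccc(OCc3ccccc3)c(OCc3ccccc3)c1)O2
F8 | step 15 | 5,7,3',4'-tetra-O-benzylepicatechin-(4β→6)-8-bromo-5,7,3',4'-tetra-O-benzylcatechin | c1ccccc1COc1cc(OCc2ccccc2)c2c(c1)O[C@H](c1ccc(OCc3ccccc3)c(OCc3ccccc3)c1)[C@H](O)[C@H]2c1c(OCc2ccccc2)c(Br)c2c(c1OCc1ccccc1)C[C@H](O)[C@@H](c1ccc(OCc3ccccc3)c(OCc3ccccc3)c1)O2
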